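## The problem

Compound 20 is a 2,3-trans-disubstituted 2,3-dihydro-1,4-benzodioxine. Ring A (allyl at C7, methoxy at C5) is fused to the dioxane ring B (O1–C2–C3–O4); C2 carries the syringyl ring C with a free phenol, C3 a methyl group, and both centres are (R). The two ring oxygens are not equivalent, O4 lying next to the ring A methoxy group and O1 not, so the C2–C3 unit must be joined to ring A with defined regiochemistry; this is secured if the two aryl–oxygen bonds arise in two different events. The two stereocentres are adjacent and have to be fixed absolutely and relative to each other. C2 is a benzylic ether carbon on an electron-rich ring and could in principle be corrected toward the more stable trans isomer, but C3 has no such outlet; C3 must therefore be installed cleanly, and C2 is best set by a reagent that does not depend on C3 for induction. The allyl group excludes hydrogenolysis, late electrophilic halogenation, and strong bases or metal hydrides that move the double bond into conjugation; the ring C phenol must be masked through the organometallic and oxidative steps and released without acid, which would ionise the C2–O1 bond. The feature to exploit is the substitution pattern of the two sp3 carbons: C3 bears one oxygen (O4), one methyl group and C2, and C2 bears one oxygen (O1), one aryl group (ring C) and C3. A carbon of this kind is what a chloromethylene unit inserted into a B–C bond becomes once its chloride has been displaced by a nucleophile delivered through boron, so methyl, aryloxide, aryl and finally O1 (in place of boron itself) can each be introduced by a 1,2-shift whose stereochemical course is dictated by a chiral diol on boron.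

## Retrosynthesis

**O–Si bond of ring C.** Target 20 is traced to its triisopropylsilyl ether 19. The phenol cannot be free when an arylmagnesium reagent is made or when a palladium alkoxide is formed. A benzyl ether is excluded because hydrogenolysis would saturate the allyl group, an acetal because its removal needs acid at a benzylic ether, and the smaller tert-butyldimethylsilyl group is less secure toward perborate and carbonate. The forward step only has to cleave a hindered aryl silyl ether with buffered fluoride.

**O1–aryl bond of ring B.** Ring B of 19 is opened at the O1–C8a bond to give bromo alcohol 18. Cutting O1–C2 instead would make the ring closure a substitution at the benzylic stereocentre, with cation character and risk to its configuration; cutting at C3 would do the same to the centre that cannot be corrected. With the chosen cut both sp3 centres are spectators of the ring closure, and the ring A oxygen becomes a bromine that can be placed by brominating eugenol. The forward reaction is an intramolecular palladium-catalysed C–O coupling of a secondary benzylic alcohol that must not oxidise the carbinol or touch the allyl group.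

**C2–O1 bond to C2–B.** Alcohol 18 is derived from boronic ester 17 by oxidation with retention. This turns C2 into a boron-bound carbon and opens the way to building it by migrations on boron. The precursor is no simpler in atom count, but its C2 configuration is now a matter of boron chemistry.

**C2–C3 and C2–aryl bonds (key disconnection).** Boronic ester 17 is cut at both carbon–carbon bonds of C2, leading to the (1S)-1-aryloxyethyl boronic ester 10, arylmagnesium bromide 13 and a one-carbon chloromethylene carbenoid (specified in step 7); α-chloro boronic ester 15 lies between them. The neighbouring cuts (aryl metal addition to an α-aryloxy aldehyde, or hydride addition to an α-aryloxy ketone) rely on substrate control next to an epimerisable centre. Here the diol on boron decides the C2 configuration and the arylation is stereospecific. Precursor 10 has a single stereocentre and no ring C. The forward reaction must deliver diol-controlled insertion and must favour migration over loss of the C3 aryloxide.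

**C3–O4 bond.** Boronic ester 10 is cut at the C3–oxygen bond into (1R)-1-chloroethyl boronic ester 5 and bromophenol 7, which reacts as its phenolate 8. The ether oxygen thus enters as a nucleophile with inversion, and the regiochemistry of ring A is fixed because only one oxygen is present. The forward reaction asks a hindered phenolate to displace a secondary chloride through boron without epimerisation.

**C3–methyl bond.** Chloride 5 is traced to methylboronic ester 3 by removal of the inserted chloromethylene carbon, and 3 to methylboronic acid 1 and (1S,2S)-diol 2. The same diol then controls both stereocentres of the target and is released again at the oxidation.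

**Aromatic building blocks.** Bromophenol 7 comes from eugenol 6 by ortho bromination, which brings the allyl and methoxy groups of ring A in from the start. Grignard reagent 13 comes from silyl ether 12 and this from 4-bromo-2,6-dimethoxyphenol 11.

## Roads not taken

**Alternative 1:** Both C–O bonds of ring B would be made in one flask. The phenoxide of 4-bromo-3-hydroxy-5-methoxybenzaldehyde A3 would open the cis-epoxide A2 at its benzylic carbon with inversion (O1–C2), and the released C3 alkoxide would displace the ring A bromide under CuI, 1,10-phenanthroline and Cs2CO3 (O4–aryl) to give benzodioxane aldehyde A1.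
- Merits: it is the most convergent plan, the regiochemistry of the two oxygens follows from phenol versus bromide, and both centres come from one asymmetric epoxidation.
- Weak points: the benzylic carbon of A2 sits on a strongly donor-substituted ring, so the opening is likely to have cation character and inversion at C2 is not assured. A2 itself requires a cis-alkene and an enantioselective epoxidation. The pivalate is exposed to phenoxide and carbonate at high temperature. A1 still needs the formyl group converted into allyl (reduction, activation, vinyl coupling) and the ester removed.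
- Comparison: this road reaches ring B in one step where the chosen plan needs three (steps 7–9), which is a real advantage. The chosen plan sets against it a C2 centre that does not depend on a clean SN2 reaction at a cation-stabilised epoxide carbon, and an allyl group carried unchanged from eugenol, so that nothing remains to be done on ring A after cyclisation.

**Alternative 2:** The cut is the same O1–aryl bond as in step 9, but bromo alcohol A5 would come from the chiral pool: a lactic acid derivative supplies C3, ring C is added to give α-aryloxy ketone A6, and hydride reduction sets C2. Pd(OAc)2 with a bulky di-tert-butylbiarylphosphine and Cs2CO3 then closes A5 to the methoxymethyl ether A4.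
- Merits: every step is routine, no cryogenic carbenoid or stoichiometric chiral diol is needed, and the step count is equal to or one lower than that of the chosen plan. On practicality this is the stronger route.
- Weak points: A6 has an acidic C3–H between a carbonyl and an aryloxy group and can epimerise during Grignard addition or work-up. Its reduction is substrate-controlled; the threo alcohol needed is the polar Felkin–Anh product, whereas chelation favours erythro, so a mixture requiring separation is likely. Release of the phenol from A4 needs acid at a benzylic ether, although a silyl group could be substituted.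
- Comparison: the chosen plan sets against the practical advantage that both centres arise from stereospecific migrations under one recoverable diol, with no enolisable stereocentre at any stage. Because this road shares its endgame with the chosen plan, it is kept as the fallback for the key step.

**Alternative 3:** Ring B would be closed at O4–C3 while C3 gains its hydrogen. Under Co(salen), an N-fluoropyridinium oxidant and PhSiH3, the ring A phenol of the (S)-1-arylallyl aryl ether A8 would add in the Markovnikov sense across the vinyl group to give bromo benzodioxane A7.
- Merits: the methyl group and the ring form together from a vinyl group, A8 is accessible by a catalytic enantioselective allylic etherification, and the conditions tolerate the aryl bromide.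
- Weak points: C3 is created in the cyclisation under substrate control from C2 alone, and the trans to cis preference of a six-membered closure through a radical or organocobalt intermediate is not predictable with confidence. The nucleophile is an electron-rich catechol monoether exposed to an oxidant. The intermediate at C3 lies next to a doubly activated C2–H. A7 still requires an allyl cross-coupling at bromine and ester cleavage.
- Comparison: if the diastereoselectivity were high, this road would be the shortest to ring B. The chosen plan sets against it two centres fixed by stereospecific events and an allyl group that never has to be introduced by coupling.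

Key step: step 7

Assumption: the (1S,2S)-diol 2 is taken to deliver the (R)-α-chloro boronic esters in both insertions (steps 2 and 7), the accepted sense for C2-symmetric 1,2-diol boronic esters; were it the reverse, the (1R,2R)-diol would be used throughout and nothing else would change.

## Route

Step 1
Reactants: 1 methylboronic acid; 2 (1S,2S)-1,2-dicyclohexylethane-1,2-diol
Product: 3 (4S,5S)-4,5-dicyclohexyl-2-methyl-1,3,2-dioxaborolane
Conditions: MgSO4, Et2O, rt
Reagents that add atoms: none
Why: Condensation of a boronic acid with a 1,2-diol to the cyclic boronic ester, driven by removal of water; the hindered ester is stable to chromatography and to the organometallic steps that follow, and no stereocentre is formed.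

Step 2
Reactants: 3 (4S,5S)-4,5-dicyclohexyl-2-methyl-1,3,2-dioxaborolane
Product: 5 (4S,5S)-2-[(1R)-1-chloroethyl]-4,5-dicyclohexyl-1,3,2-dioxaborolane, via lithium (dichloromethyl)methylborate 4 (not isolated)
Conditions: CH2Cl2, n-BuLi, THF, −100 °C; then 3; ZnCl2, −100 °C → rt
Reagents that add atoms: (dichloromethyl)lithium, made in the flask from dichloromethane and n-BuLi, [Li]C(Cl)Cl
Why: Matteson homologation: preformed LiCHCl2 adds to boron to give borate 4, and on warming ZnCl2 assists loss of one of the two diastereotopic chlorides while the methyl group shifts from boron to carbon; the C2-symmetric diol selects the chloride that leaves and so sets the (1R) centre that becomes C3.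

Step 3
Reactants: 6 eugenol (4-allyl-2-methoxyphenol)
Product: 7 4-allyl-2-bromo-6-methoxyphenol
Conditions: NBS, i-Pr2NH (cat.), CH2Cl2, 0 °C, dark
Reagents that add atoms: N-bromosuccinimide, O=C1CCC(=O)N1Br
Why: Electrophilic aromatic bromination directed ortho to the hydroxyl by the amine-derived N-bromoamine; the para position is blocked by the allyl group, and ring substitution of the activated guaiacol nucleus should outrun ionic addition to the isolated terminal alkene at 0 °C.

Step 4
Reactants: 7 4-allyl-2-bromo-6-methoxyphenol; 5 (4S,5S)-2-[(1R)-1-chloroethyl]-4,5-dicyclohexyl-1,3,2-dioxaborolane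
Product: 10 (4S,5S)-2-[(1S)-1-(4-allyl-2-bromo-6-methoxyphenoxy)ethyl]-4,5-dicyclohexyl-1,3,2-dioxaborolane, via sodium phenolate 8 (not isolated), via sodium aryloxyborate 9 (not isolated)
Conditions: NaH (slight deficit), THF, 0 °C; then 5, DMSO, rt → 50 °C
Reagents that add atoms: none
Why: Nucleophilic substitution of an α-chloro boronic ester through boron, the reaction type used with alkoxides on the same esters: phenolate 8 adds to boron to give borate 9 and the aryloxy group shifts to carbon anti to the C–Cl bond, so the (1R)-chloride gives the (1S)-ether by inversion; DMSO raises the reactivity of the hindered phenolate.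

Step 5
Reactants: 11 4-bromo-2,6-dimethoxyphenol
Product: 12 (4-bromo-2,6-dimethoxyphenoxy)triisopropylsilane
Conditions: i-Pr3SiCl, imidazole, DMF, rt → 40 °C
Reagents that add atoms: chlorotriisopropylsilane, CC(C)[Si](Cl)(C(C)C)C(C)C
Why: Silylation of a phenol with a trialkylsilyl chloride under imidazole catalysis; the flanking methoxy groups slow the reaction but are small enough to admit the triisopropylsilyl group, chosen for its resistance to perborate and carbonate later.

Step 6
Reactants: 12 (4-bromo-2,6-dimethoxyphenoxy)triisopropylsilane
Product: 13 [3,5-dimethoxy-4-(triisopropylsilyloxy)phenyl]magnesium bromide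
Conditions: Mg turnings, I2 (crystal), THF, 45 °C; kept as a titrated solution
Reagents that add atoms: magnesium, [Mg]
Why: Grignard reagent formation by insertion of magnesium into the aryl C–Br bond; the silyl ether and methoxy groups are inert, and the silyl group has no path to the para carbanion.

Step 7
Reactants: 10 (4S,5S)-2-[(1S)-1-(4-allyl-2-bromo-6-methoxyphenoxy)ethyl]-4,5-dicyclohexyl-1,3,2-dioxaborolane; 13 [3,5-dimethoxy-4-(triisopropylsilyloxy)phenyl]magnesium bromide
Product: 17 (4S,5S)-2-[(1R,2R)-2-(4-allyl-2-bromo-6-methoxyphenoxy)-1-[3,5-dimethoxy-4-(triisopropylsilyloxy)phenyl]propyl]-4,5-dicyclohexyl-1,3,2-dioxaborolane, via lithium (dichloromethyl)borate 14 (not isolated), via α-chloro boronic ester 15 (not isolated), via bromomagnesium arylborate 16 (not isolated)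
Conditions: CH2Cl2, n-BuLi, THF, −100 °C; then 10; ZnCl2, −100 °C → rt; aq NH4Cl/pentane wash, crude 15 taken up in THF; 13, −78 °C → rt
Reagents that add atoms: (dichloromethyl)lithium, made in the flask from dichloromethane and n-BuLi, [Li]C(Cl)Cl
Why: Matteson homologation followed by Grignard substitution, two successive 1,2-metallate rearrangements on one boron atom. Preformed LiCHCl2 adds to the boron of 10 to give borate 14; on warming, ZnCl2 assists departure of one of the two diastereotopic chlorides while the 1-aryloxyethyl group shifts from boron to carbon with retention at C3, and the C2-symmetric diol decides which chloride leaves, so that chloride 15 is (1R). Grignard reagent 13 then adds to boron to give borate 16, and the aryl group migrates anti to the C–Cl bond, inverting C2 and forming the C2–aryl bond. The closest precedent is the same two-stage sequence on α-alkoxy boronic esters of chiral diols in polyol synthesis; an α-aryloxy group differs in being a better leaving group. No ring is closed. The one new stereocentre, C2, is under reagent control by the diol in the insertion and is carried through the arylation by a stereospecific invertive migration, while C3 is not touched. The step needs attack at boron in preference to the aryl bromide and the allyl group, which preforming the carbenoid (no free n-BuLi or amide base) secures. It also needs migration in preference to β-elimination of the C3 aryloxide, which low temperature, ZnCl2 binding the released chloride and the fast displacement of an α-chloride within a borate all serve.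

Step 8
Reactants: 17 (4S,5S)-2-[(1R,2R)-2-(4-allyl-2-bromo-6-methoxyphenoxy)-1-[3,5-dimethoxy-4-(triisopropylsilyloxy)phenyl]propyl]-4,5-dicyclohexyl-1,3,2-dioxaborolane
Product: 18 (1R,2R)-2-(4-allyl-2-bromo-6-methoxyphenoxy)-1-[3,5-dimethoxy-4-(triisopropylsilyloxy)phenyl]propan-1-ol
Conditions: NaBO3·4H2O, THF/H2O, rt
Reagents that add atoms: sodium perborate tetrahydrate (NaBO3·4H2O), [Na+].[O-]OB=O.O.O.O.O
Why: Oxidation of a secondary boronic ester by a peroxoborate: the peroxide oxygen adds to boron and the benzylic carbon migrates from boron to oxygen with retention, so (1R)-B becomes (1R)-OH; the mildly basic reagent spares the aryl silyl ether, the aryl bromide and the terminal alkene and limits base-induced loss of the aryloxide.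

Step 9
Reactants: 18 (1R,2R)-2-(4-allyl-2-bromo-6-methoxyphenoxy)-1-[3,5-dimethoxy-4-(triisopropylsilyloxy)phenyl]propan-1-ol
Product: 19 (2R,3R)-7-allyl-2-[3,5-dimethoxy-4-(triisopropylsilyloxy)phenyl]-5-methoxy-3-methyl-2,3-dihydro-1,4-benzodioxine
Conditions: Pd(OAc)2 (cat.), 2-(di-tert-butylphosphino)-1,1'-binaphthyl, Cs2CO3, toluene, 65 °C
Reagents that add atoms: none
Why: Buchwald–Hartwig-type intramolecular C–O coupling: zerovalent palladium formed from Pd(OAc)2 inserts into the C–Br bond, Cs2CO3 generates the palladium alkoxide, and the bulky phosphine drives C–O reductive elimination ahead of β-hydride elimination to close the six-membered ring B; neither stereocentre takes part, so the threo alcohol gives the trans (2R,3R) ring.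

Step 10
Reactants: 19 (2R,3R)-7-allyl-2-[3,5-dimethoxy-4-(triisopropylsilyloxy)phenyl]-5-methoxy-3-methyl-2,3-dihydro-1,4-benzodioxine
Product: 20 4-[(2R,3R)-7-allyl-5-methoxy-3-methyl-2,3-dihydro-1,4-benzodioxin-2-yl]-2,6-dimethoxyphenol
Conditions: Bu4NF, AcOH, THF, 0 °C
Reagents that add atoms: none
Why: Fluoride cleavage of an aryl silyl ether, driven by the Si–F bond; acetic acid buffers the liberated phenoxide so that neither the allyl group nor the benzylic C2–O1 bond para to the new phenol is disturbed.

## Compound list

1 | methylboronic acid | CB(O)O | starting material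
2 | (1S,2S)-1,2-dicyclohexylethane-1,2-diol | O[C@@H](C1CCCCC1)[C@@H](O)C1CCCCC1 | starting material
3 | (4S,5S)-4,5-dicyclohexyl-2-methyl-1,3,2-dioxaborolane | CB1O[C@@H](C2CCCCC2)[C@H](C2CCCCC2)O1 | intermediate
4 | lithium (4S,5S)-4,5-dicyclohexyl-2-(dichloromethyl)-2-methyl-1,3,2-dioxaborolan-2-uide (not isolated) | [Li+].C[B-]1(C(Cl)Cl)O[C@@H](C2CCCCC2)[C@H](C2CCCCC2)O1 | intermediate
5 | (4S,5S)-2-[(1R)-1-chloroethyl]-4,5-dicyclohexyl-1,3,2-dioxaborolane | C[C@H](Cl)B1O[C@@H](C2CCCCC2)[C@H](C2CCCCC2)O1 | intermediate
6 | eugenol (4-allyl-2-methoxyphenol) | C=CCc1ccc(O)c(OC)c1 | starting material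
7 | 4-allyl-2-bromo-6-methoxyphenol | C=CCc1cc(Br)c(O)c(OC)c1 | intermediate
8 | sodium 4-allyl-2-bromo-6-methoxyphenolate (not isolated) | [Na+].[O-]c1c(Br)cc(CC=C)cc1OC | intermediate
9 | sodium (4S,5S)-2-(4-allyl-2-bromo-6-methoxyphenoxy)-2-[(1R)-1-chloroethyl]-4,5-dicyclohexyl-1,3,2-dioxaborolan-2-uide (not isolated) | [Na+].C[C@H](Cl)[B-]1(Oc2c(Br)cc(CC=C)cc2OC)O[C@@H](C3CCCCC3)[C@H](C3CCCCC3)O1 | intermediate
10 | (4S,5S)-2-[(1S)-1-(4-allyl-2-bromo-6-methoxyphenoxy)ethyl]-4,5-dicyclohexyl-1,3,2-dioxaborolane | C=CCc1cc(OC)c(O[C@H](C)B2O[C@@H](C3CCCCC3)[C@H](C3CCCCC3)O2)c(Br)c1 | intermediate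
11 | 4-bromo-2,6-dimethoxyphenol | COc1cc(Br)cc(OC)c1O | starting material
12 | (4-bromo-2,6-dimethoxyphenoxy)triisopropylsilane | COc1cc(Br)cc(OC)c1O[Si](C(C)C)(C(C)C)C(C)C | intermediate
13 | [3,5-dimethoxy-4-(triisopropylsilyloxy)phenyl]magnesium bromide | COc1cc([Mg]Br)cc(OC)c1O[Si](C(C)C)(C(C)C)C(C)C | intermediate
14 | lithium (4S,5S)-2-[(1S)-1-(4-allyl-2-bromo-6-methoxyphenoxy)ethyl]-4,5-dicyclohexyl-2-(dichloromethyl)-1,3,2-dioxaborolan-2-uide (not isolated) | [Li+].C=CCc1cc(OC)c(O[C@H](C)[B-]2(C(Cl)Cl)O[C@@H](C3CCCCC3)[C@H](C3CCCCC3)O2)c(Br)c1 | intermediate
15 | (4S,5S)-2-[(1R,2R)-2-(4-allyl-2-bromo-6-methoxyphenoxy)-1-chloropropyl]-4,5-dicyclohexyl-1,3,2-dioxaborolane (not isolated) | C=CCc1cc(OC)c(O[C@H](C)[C@H](Cl)B2O[C@@H](C3CCCCC3)[C@H](C3CCCCC3)O2)c(Br)c1 | intermediate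
16 | bromomagnesium (4S,5S)-2-[(1R,2R)-2-(4-allyl-2-bromo-6-methoxyphenoxy)-1-chloropropyl]-4,5-dicyclohexyl-2-[3,5-dimethoxy-4-(triisopropylsilyloxy)phenyl]-1,3,2-dioxaborolan-2-uide (not isolated) | Br[Mg+].C=CCc1cc(OC)c(O[C@H](C)[C@H](Cl)[B-]2(c3cc(OC)c(O[Si](C(C)C)(C(C)C)C(C)C)c(OC)c3)O[C@@H](C3CCCCC3)[C@H](C3CCCCC3)O2)c(Br)c1 | intermediate
17 | (4S,5S)-2-[(1R,2R)-2-(4-allyl-2-bromo-6-methoxyphenoxy)-1-[3,5-dimethoxy-4-(triisopropylsilyloxy)phenyl]propyl]-4,5-dicyclohexyl-1,3,2-dioxaborolane | C=CCc1cc(OC)c(O[C@H](C)[C@H](B2O[C@@H](C3CCCCC3)[C@H](C3CCCCC3)O2)c2cc(OC)c(O[Si](C(C)C)(C(C)C)C(C)C)c(OC)c2)c(Br)c1 | intermediate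
18 | (1R,2R)-2-(4-allyl-2-bromo-6-methoxyphenoxy)-1-[3,5-dimethoxy-4-(triisopropylsilyloxy)phenyl]propan-1-ol | C=CCc1cc(OC)c(O[C@H](C)[C@H](O)c2cc(OC)c(O[Si](C(C)C)(C(C)C)C(C)C)c(OC)c2)c(Br)c1 | intermediate
19 | (2R,3R)-7-allyl-2-[3,5-dimethoxy-4-(triisopropylsilyloxy)phenyl]-5-methoxy-3-methyl-2,3-dihydro-1,4-benzodioxine | C=CCc1cc(OC)c2c(c1)O[C@H](c1cc(OC)c(O[Si](C(C)C)(C(C)C)C(C)C)c(OC)c1)[C@@H](C)O2 | intermediate
20 | 4-[(2R,3R)-7-allyl-5-methoxy-3-methyl-2,3-dihydro-1,4-benzodioxin-2-yl]-2,6-dimethoxyphenol | C=CCc1cc(OC)c2c(c1)O[C@H](c1cc(OC)c(O)c(OC)c1)[C@@H](C)O2 | target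

## Step count and risks

Total step count: 10. Longest linear sequence: 7 steps (steps 1, 2, 4, 7, 8, 9 and 10, from methylboronic acid 1).

**Step 7 (key step).**
- What may go wrong: the aryloxide on C3 is a better leaving group than the alkoxides for which this sequence is established, so β-elimination from either borate, or Lewis-acid-induced elimination from the chloride, may compete with migration. The electron-poor α-aryloxyalkyl group may also migrate slowly, allowing the carbenoid to decompose, and chloride exchange may erode the C2 configuration before the Grignard reagent is added.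
- Fallback: alcohol 18 is reached from phenol 7 and Grignard reagent 13 without boron. Mitsunobu reaction of 7 with methyl (S)-lactate (PPh3, diisopropyl azodicarboxylate, THF) gives, with inversion, methyl (2R)-2-(4-allyl-2-bromo-6-methoxyphenoxy)propanoate F1. Me(MeO)NH·HCl and i-PrMgCl at −20 °C convert it into (2R)-2-(4-allyl-2-bromo-6-methoxyphenoxy)-N-methoxy-N-methylpropanamide F2. Reagent 13 adds once to give (2R)-2-(4-allyl-2-bromo-6-methoxyphenoxy)-1-[3,5-dimethoxy-4-(triisopropylsilyloxy)phenyl]propan-1-one F3. Reduction with LiBH(s-Bu)3 at −78 °C, for which the polar Felkin–Anh model predicts the threo alcohol, rejoins the route at 18, so that steps 7 and 8 are both bypassed.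

**Step 4.**
- What may go wrong: the doubly ortho-substituted, weakly basic phenolate may attack the shielded boron slowly, so that exchange with the liberated chloride epimerises the carbon that becomes C3, or the substitution stalls.
- Fallback: the electrophile is changed. From boronic ester 3, insertion of LiCHBr2 (CH2Br2 and LiN(i-Pr)2 in THF at −78 °C, then ZnCl2) gives (4S,5S)-2-[(1R)-1-bromoethyl]-4,5-dicyclohexyl-1,3,2-dioxaborolane F4. Its better leaving group should let phenolate 8 react at or below room temperature, ahead of halide exchange, and the route is rejoined at 10.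

**Step 9.**
- What may go wrong: β-hydride elimination from the benzylic palladium alkoxide (oxidation of the carbinol with reduction of the C–Br bond), Heck-type consumption of the terminal alkene by the arylpalladium intermediate, or migration of the allyl double bond by a palladium hydride.
- Fallback: the metal and the mechanism are changed. Bromo alcohol 18 is closed directly to 19 by an Ullmann-type coupling with CuI, 3,4,7,8-tetramethyl-1,10-phenanthroline and Cs2CO3 in toluene at 110 °C. A copper alkoxide has neither a fast β-hydride elimination nor a Heck pathway, and no new compound is made.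

**Step 3.**
- What may go wrong: addition of bromine across the allyl double bond or allylic bromination competing with ring substitution, and substitution para to the methoxy group.
- Fallback: the alkene is masked while the ring is brominated. Eugenol 6 is treated with Br2 (two equivalents, CH2Cl2, 0 °C), which saturates the double bond and brominates ortho to the hydroxyl to give 2-bromo-4-(2,3-dibromopropyl)-6-methoxyphenol F5. Zn in AcOH/EtOH then removes the vicinal dibromide by reductive elimination and restores the allyl group, rejoining the route at 7.

## Further compounds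

F1 | step 7 | methyl (2R)-2-(4-allyl-2-bromo-6-methoxyphenoxy)propanoate | C=CCc1cc(OC)c(O[C@H](C)C(=O)OC)c(Br)c1
F2 | step 7 | (2R)-2-(4-allyl-2-bromo-6-methoxyphenoxy)-N-methoxy-N-methylpropanamide | C=CCc1cc(OC)c(O[C@H](C)C(=O)N(C)OC)c(Br)c1
F3 | step 7 | (2R)-2-(4-allyl-2-bromo-6-methoxyphenoxy)-1-[3,5-dimethoxy-4-(triisopropylsilyloxy)phenyl]propan-1-one | C=CCc1cc(OC)c(O[C@H](C)C(=O)c2cc(OC)c(O[Si](C(C)C)(C(C)C)C(C)C)c(OC)c2)c(Br)c1
F4 | step 4 | (4S,5S)-2-[(1R)-1-bromoethyl]-4,5-dicyclohexyl-1,3,2-dioxaborolane | C[C@H](Br)B1O[C@@H](C2CCCCC2)[C@H](C2CCCCC2)O1
F0 | step 9 | none | none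
F5 | step 3 | 2-bromo-4-(2,3-dibromopropyl)-6-methoxyphenol (racemic side chain) | COc1cc(CC(Br)CBr)cc(Br)c1O
A1 | alternative 1 | (2R,3R)-2-[3,5-dimethoxy-4-(pivaloyloxy)phenyl]-5-methoxy-3-methyl-2,3-dihydro-1,4-benzodioxine-7-carbaldehyde | O=Cc1cc(OC)c2c(c1)O[C@H](c1cc(OC)c(OC(=O)C(C)(C)C)c(OC)c1)[C@@H](C)O2
A2 | alternative 1 | 2,6-dimethoxy-4-[(2S,3R)-3-methyloxiran-2-yl]phenyl pivalate | C[C@H]1O[C@H]1c1cc(OC)c(OC(=O)C(C)(C)C)c(OC)c1
A3 | alternative 1 | 4-bromo-3-hydroxy-5-methoxybenzaldehyde | O=Cc1cc(O)c(Br)c(OC)c1
A4 | alternative 2 | (2R,3R)-7-allyl-2-[3,5-dimethoxy-4-(methoxymethoxy)phenyl]-5-methoxy-3-methyl-2,3-dihydro-1,4-benzodioxine | C=CCc1cc(OC)c2c(c1)O[C@H](c1cc(OC)c(OCOC)c(OC)c1)[C@@H](C)O2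
A5 | alternative 2 | (1R,2R)-2-(4-allyl-2-bromo-6-methoxyphenoxy)-1-[3,5-dimethoxy-4-(methoxymethoxy)phenyl]propan-1-ol | C=CCc1cc(OC)c(O[C@H](C)[C@H](O)c2cc(OC)c(OCOC)c(OC)c2)c(Br)c1
A6 | alternative 2 | (2R)-2-(4-allyl-2-bromo-6-methoxyphenoxy)-1-[3,5-dimethoxy-4-(methoxymethoxy)phenyl]propan-1-one | C=CCc1cc(OC)c(O[C@H](C)C(=O)c2cc(OC)c(OCOC)c(OC)c2)c(Br)c1
A7 | alternative 3 | 4-[(2R,3R)-7-bromo-5-methoxy-3-methyl-2,3-dihydro-1,4-benzodioxin-2-yl]-2,6-dimethoxyphenyl pivalate | Brc1cc(OC)c2c(c1)O[C@H](c1cc(OC)c(OC(=O)C(C)(C)C)c(OC)c1)[C@@H](C)O2
A8 | alternative 3 | 4-[(1S)-1-(5-bromo-2-hydroxy-3-methoxyphenoxy)prop-2-en-1-yl]-2,6-dimethoxyphenyl pivalate | C=C[C@H](Oc1cc(Br)cc(OC)c1O)c1cc(OC)c(OC(=O)C(C)(C)C)c(OC)c1
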